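## Analysis of the target

Germacrane-type numbering is used throughout: C1 is the enol-ether carbon on the ring oxygen, C2 its olefinic CH, C3 the ring CH2, C4 the methyl-bearing ether carbon, C5 the exocyclic olefinic CH, C6 the olefinic carbon on the lactone oxygen, C7 and C11 the β- and α-carbons of the butenolide, C8 the CH carrying the methacrylate, C9 a CH2, C10 the tertiary carbinol, C12 the lactone carbonyl, C13 the acetoxymethyl carbon, and C14 and C15 the methyls on C10 and C4. Target 41 is a ten-membered carbocycle C1–C10 that an oxygen bridge between C1 and C4 turns into an 11-oxabicyclo[6.2.1]undecane, fused at C6–C7 to an α,β-unsaturated γ-lactone. The five-membered oxygen ring is a 4,5-dihydrofuran (O–C1=C2 enol ether), and the lactone is a γ-ylidene butenolide whose exocyclic C5=C6 bond is E, with C4 and C7 cis inside the nine-membered oxacycle. There are three stereocentres: C4 (R, fully substituted ether carbon), C8 (R, secondary ester) and C10 (S, tertiary alcohol). C8 and C10 are 1,3-syn dioxygenated and can be related to each other, whereas C4 lies across the flat dihydrofuran from both and must be set on its own in absolute terms. The sensitive groups are the enol ether next to a tertiary allylic alcohol (acid, electrophilic oxidants), the enol lactone (nucleophiles), the methacrylate, and the C13 acetate, which is expelled once a dienolate of the butenolide is formed; C8–H is vinylogously acidic in the final compound. The hard parts are the medium ring, the fully substituted C4–O stereocentre (few catalytic asymmetric methods exist for tertiary ethers), and the order in which the functions are unveiled. The strategy rests on one feature: C1–C2–C3–C4 plus the bridging oxygen is a cyclobutanone (C1 carbonyl, C4 quaternary α-carbon) with one oxygen inserted into its C1–C4 bond, so C4 can be made as an all-carbon quaternary centre and converted into the ether centre with retention.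

## Retrosynthetic reasoning

**C13–O acetyl bond (41 ⇒ 40 ⇒ 39).** The acetate is put on last. A leaving group on C13 cannot be present while C6 acts as a nucleophile, because the dienolate would expel it. Acylation of diol 40 only has to distinguish a primary from a tertiary hydroxyl. Diol 40 comes from bis-silyl ether 39 by fluoride.

**C5=C6 bond (39 ⇒ 36).** The nine-membered oxacycle is opened at C5=C6. This is the one ring bond whose formation also creates the ylidene butenolide, and the ring then dictates the olefin geometry (C4 cis to C7). The forward reaction is an intramolecular vinylogous aldol condensation between the γ-CH2 of the butenolide and the C5 aldehyde of 36. That aldehyde is attached to the fully substituted C4, so it cannot enolise or epimerise.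

**C8 ester and C5 oxidation level (36 ⇒ 35 ⇒ 34 ⇒ 33).** The methacrylate is installed on diol 33 before ring closure, where secondary versus tertiary selectivity is unambiguous. C5 is carried as a triethylsilyl ether, removed selectively beside the C13 tert-butyldimethylsilyl ether and then oxidised.

**C10–C14 bond (33 ⇒ 31).** The tertiary carbinol is cut at its methyl group. Adding a methyl organometallic to the C10 ketone of 31 lets the free C8 hydroxyl control C10 through a six-membered chelate, which gives the required syn relationship. The reverse polarity (dihydrofuranyl nucleophile on a methyl ketone) would give the anti isomer under the same control.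

**C8–C9 bond (31 ⇒ 23 + 28).** An aldol disconnection divides the skeleton into methyl ketone 23 (C1–C5, C9, C10, C15) and aldehyde 28 (C6–C8, C11–C13). Ketone 23 can enolise only at its methyl group, and the C8 configuration is set by a chiral boron reagent, since C4 is too remote to help or interfere. The butenolide is brought in at the lactone oxidation level, because a furan could not later be oxidised in the presence of the enol ether.

**Butenolide aldehyde (28 ⇒ 27 ⇒ 26 ⇒ 25 ⇒ 24).** The substituents at C7 and C11 are attached to dibromide 24 by two cross-couplings that exploit the different reactivity of the β- and α-bromides. The C8 aldehyde is unmasked from a vinyl group.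

**C1–C10 bond (23 ⇒ 21 ⇒ 19 ⇒ 18).** The acetyl group is attached by acylating the C1-lithiated enol ether 22, made from dihydrofuran 21, which comes from lactone 18 by reduction to lactol 19 and dehydration. A masked acetyl anion added directly to 18 would, after unmasking, give a hydroxy-1,2-dione whose tertiary hydroxyl can close on either carbonyl. The route through 21 avoids that ambiguity.

**C5 (18 ⇒ 17 ⇒ 15).** The vinyl group of 15 is the latent C5. It is cleaved immediately after the key step, while the molecule carries no enol ether, and stored as a silyl ether.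

**O–C1 and O–C4 bonds (15 ⇒ 13).** Both C–O bonds of the oxolane are made at once by a peracid Baeyer–Villiger oxidation of cyclobutanone 13. The gain is that the fully substituted ether centre becomes an α-quaternary ketone centre, for which catalytic asymmetric methods are reliable. The forward reaction must migrate C4 (not C2) with retention and leave the vinyl group alone.

**Cyclobutanone (13 ⇒ 12 ⇒ 11 ⇒ 10 ⇒ 4 + 6).** The C1–C4 bond and the C4 stereocentre come from a palladium-catalysed asymmetric ring expansion of the allylic carbonate 12 of an alkenylcyclopropanol. This is assembled from iodide 4 (from alkynol 1 via 3) and cyclopropanone 9, released from hemiacetal 6 (from silyl ketal 5).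

## Alternatives that were turned down

**Alternative 1:** The C2–C3 and C1–C10 bonds are cut, so that C1 and C2 come from acetylene A4, C3–C5 and C15 from epoxide A2, and C8–C13 from N-methoxy-N-methylamide A3. In the forward direction the monolithium derivative of A4 opens A2 at its unsubstituted ring carbon, the alkyne terminus is deprotonated again in the same flask and acylated by A3, and the open-chain ynone A1 results.
- For: three fragments are joined in one operation, no strained or volatile intermediate is involved, and C4 comes from an epoxide that catalytic asymmetric epoxidation supplies routinely. On convergence this plan is stronger than the chosen one, which runs twelve linear steps before its fragments meet.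
- Against: A1 contains no ring. The oxolane must still be closed by adding the C4 hydroxyl to C1, the alkyne carbon next to the carbonyl. That is the anti-conjugate position of the ynone, and the polarisation of the triple bond works against it. The C14 methyl and the medium ring are also still missing, and an acid-labile silyloxyfuran must survive all of it.
- Comparison: the chosen route has both C–O bonds of the oxolane in place from step 8, with the site of oxygen attachment fixed by migratory aptitude and not by the electronics of an ynone.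

**Alternative 2:** The O–C1 bond and the C5=C6 double bond are removed together, leading back to the ten-membered keto epoxide A6. In the forward direction a base removes the C6 hydrogen of A6, the dienolate opens the 4,5-epoxide to form C5=C6, and the freed C4 alkoxide adds across the ring to the C1 ketone to give hemiketal A5.
- For: the step probably mirrors the biogenesis, forms the ylidene butenolide and the oxygen bridge in one mild operation, and carries both esters already. In late-stage step economy it is stronger than the chosen route, which needs two more steps after ring closure.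
- Against: it presupposes A6, a ten-membered carbocycle with a trans-annularly placed ketone and epoxide and all stereocentres, and says nothing about how that ring is made. The dienolate that opens the epoxide is the same species that expels the C13 acetate. A5 must still lose water toward C2 beside a tertiary alcohol.
- Comparison: the chosen strategy never needs an unbridged ten-membered carbocycle and sets C4 by a stereospecific shift on a small ring.

**Alternative 3:** The C1=C2 bond is cut, leading back to ester A8, in which the C4 tertiary homoallylic alcohol is acylated by the acid that carries C1 and C8–C10. In the forward direction a low-valent titanium alkylidene reagent engages the terminal alkene and the ester carbonyl, and carbonyl–olefin metathesis closes dihydrofuran A7.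
- For: both halves are united by an esterification, the enol ether is formed with the C10 oxygen already present, and the C10 centre can come from the chiral pool. On C10 this plan is stronger than the chelation-controlled methyl addition of step 19.
- Against: A8 is an ester of a tertiary alcohol with an acid that is fully substituted at its α-carbon, so it is hard to make and hard to olefinate. The reagent is used in large excess and is strongly reducing. The C4 tertiary alcohol must still be made by a separate asymmetric construction, which is exactly the problem the chosen key step solves. The furan of A7 must later be oxidised regioselectively to the butenolide in the presence of the electron-rich enol ether.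
- Comparison: the step count is similar, and the chosen route avoids the hindered ester and the late furan oxidation.

Key step: step 8

Assumption: (−)-Ipc2BCl in step 18 is taken to give Re-face attack on aldehyde 28; if that sense proves opposite, the mirror-image reagent is used and nothing else changes. In step 7 whichever diphosphine enantiomer delivers (R) at C4 is taken.

## Route

Step 1
Reactants: 1 but-2-yn-1-ol
Product: 3 (Z)-3-iodobut-2-en-1-ol, via cyclic alkenylalanate 2 (not isolated)
Conditions: NaAlH2(OCH2CH2OMe)2, THF, 0 °C → rt; then I2, −78 → 0 °C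
Reagents that add atoms: iodine, II
Why: Hydroxyl-directed trans-hydroalumination of the propargylic alcohol places aluminium on C3 inside the five-membered alanate 2, cis to the CH2O group; iodinolysis of the C–Al bond with retention gives the (Z)-iodide.

Step 2
Reactants: 3 (Z)-3-iodobut-2-en-1-ol
Product: 4 (Z)-tert-butyl[(3-iodobut-2-en-1-yl)oxy]dimethylsilane
Conditions: TBSCl, imidazole, CH2Cl2, 0 °C → rt
Reagents that add atoms: tert-butyl(chloro)dimethylsilane, CC(C)(C)[Si](C)(C)Cl
Why: Standard silylation of a primary alcohol; it removes the acidic proton before the halogen–metal exchange.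

Step 3
Reactants: 5 (1-ethoxycyclopropoxy)trimethylsilane
Product: 6 1-ethoxycyclopropan-1-ol
Conditions: MeOH, rt
Reagents that add atoms: none
Why: Methanolysis of the labile silyl ketal frees the hemiacetal, the storable precursor of cyclopropanone.

Step 4
Reactants: 4 (Z)-tert-butyl[(3-iodobut-2-en-1-yl)oxy]dimethylsilane; 6 1-ethoxycyclopropan-1-ol
Product: 10 1-[(Z)-4-{[tert-butyl(dimethyl)silyl]oxy}but-2-en-2-yl]cyclopropan-1-ol, via alkenyllithium 7 (not isolated), via alkenylmagnesium bromide 8 (not isolated), via cyclopropanone 9 (not isolated)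
Conditions: 4, t-BuLi (2 equiv), Et2O, −78 °C; MgBr2·OEt2, −78 → 0 °C; 6 pretreated with MeMgBr (1 equiv), THF, 0 °C; combine, 0 → 40 °C; aq. NH4Cl
Reagents that add atoms: none
Why: Iodine–lithium exchange and transmetalation to magnesium proceed with retention of olefin geometry; the bromomagnesium salt of 6 releases cyclopropanone 9, which the alkenylmagnesium reagent 8 traps by 1,2-addition.

Step 5
Reactants: 10 1-[(Z)-4-{[tert-butyl(dimethyl)silyl]oxy}but-2-en-2-yl]cyclopropan-1-ol
Product: 11 1-[(Z)-4-hydroxybut-2-en-2-yl]cyclopropan-1-ol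
Conditions: Bu4NF, THF, 0 °C
Reagents that add atoms: none
Why: Fluoride desilylation under non-acidic conditions, so the acid-sensitive alkenylcyclopropanol is not ring-expanded prematurely.

Step 6
Reactants: 11 1-[(Z)-4-hydroxybut-2-en-2-yl]cyclopropan-1-ol
Product: 12 (Z)-3-(1-hydroxycyclopropyl)but-2-en-1-yl methyl carbonate
Conditions: ClCO2Me, pyridine, CH2Cl2, 0 °C
Reagents that add atoms: methyl chloroformate, COC(=O)Cl
Why: Acylation is selective for the primary allylic hydroxyl over the hindered tertiary cyclopropanol.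

Step 7
Reactants: 12 (Z)-3-(1-hydroxycyclopropyl)but-2-en-1-yl methyl carbonate
Product: 13 (R)-2-methyl-2-vinylcyclobutan-1-one
Conditions: Pd2(dba)3·CHCl3 (cat.), N,N'-(trans-cyclohexane-1,2-diyl)bis[2-(diphenylphosphino)benzamide] (cat., using the enantiomer that gives the (R)-ketone), tetramethylguanidine (cat.), PhMe, rt
Reagents that add atoms: none
Why: Catalytic asymmetric Wagner–Meerwein shift: zerovalent palladium ionises the allylic carbonate, and a cyclopropane C–C bond migrates to the methyl-bearing allyl terminus, driven by strain release and C=O formation. The chiral diphosphine selects the face of that terminus and so sets the quaternary centre (R); the volatile ketone is kept in solution.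

Step 8
Reactants: 13 (R)-2-methyl-2-vinylcyclobutan-1-one
Product: 15 (R)-5-methyl-5-vinyldihydrofuran-2(3H)-one, via tetrahedral peroxy adduct 14 (not isolated)
Conditions: mCPBA, NaHCO3, CH2Cl2, 0 °C
Reagents that add atoms: 3-chloroperoxybenzoic acid, O=C(OO)c1cccc(Cl)c1
Why: This is a Baeyer–Villiger oxidation of a 2,2-disubstituted cyclobutanone, a well-established reaction type: the peracid adds to the strained C1 carbonyl to give adduct 14, and the fully substituted, allylic C4 then shifts from C1 to the proximal peroxide oxygen as 3-chlorobenzoate leaves, so the O–C4 and O–C1 bonds of the target form in one event. The oxolane ring is not closed end to end; it arises by enlargement of the four-membered ring through this 1,2-shift, so no other ring size can compete. No new stereocentre is created: the migrating carbon keeps the face it started on, so the (R) configuration of the all-carbon centre from step 7 becomes the (R) configuration of the C4–O centre. The step needs C4 and not C2 to migrate, which the far higher migratory aptitude of a quaternary allylic carbon over a primary one secures. It also needs the vinyl group to survive, which the strain-accelerated attack on the cyclobutanone carbonyl and the low nucleophilicity of a monosubstituted alkene secure. The NaHCO3 buffer keeps 3-chlorobenzoic acid from ionising the tertiary allylic C–O bond of 15, which would erode enantiomeric purity. Because 13 is volatile, its solution from step 7 is used directly.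

Step 9
Reactants: 15 (R)-5-methyl-5-vinyldihydrofuran-2(3H)-one
Product: 17 (R)-5-(hydroxymethyl)-5-methyldihydrofuran-2(3H)-one, via aldehyde 16 (not isolated)
Conditions: O3, CH2Cl2/MeOH, −78 °C; then NaBH4, −78 → 0 °C
Reagents that add atoms: ozone, [O-][O+]=O
Why: Ozonolysis of the terminal alkene gives aldehyde 16, which is reduced in the same flask; C4 has no hydrogen and cannot epimerise, and the γ-lactone is not reduced by NaBH4 at this temperature.

Step 10
Reactants: 17 (R)-5-(hydroxymethyl)-5-methyldihydrofuran-2(3H)-one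
Product: 18 (R)-5-methyl-5-{[(triethylsilyl)oxy]methyl}dihydrofuran-2(3H)-one
Conditions: TESCl, imidazole, CH2Cl2, 0 °C
Reagents that add atoms: chlorotriethylsilane, CC[Si](Cl)(CC)CC
Why: Standard silylation; the triethylsilyl ether can later be removed beside a tert-butyldimethylsilyl ether.

Step 11
Reactants: 18 (R)-5-methyl-5-{[(triethylsilyl)oxy]methyl}dihydrofuran-2(3H)-one
Product: 19 (5R)-5-methyl-5-{[(triethylsilyl)oxy]methyl}tetrahydrofuran-2-ol (both anomers)
Conditions: i-Bu2AlH, CH2Cl2, −78 °C
Reagents that add atoms: none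
Why: Half-reduction of a γ-lactone, which stops at the lactol oxidation level at low temperature.

Step 12
Reactants: 19 (5R)-5-methyl-5-{[(triethylsilyl)oxy]methyl}tetrahydrofuran-2-ol
Product: 21 (R)-triethyl[(2-methyl-2,3-dihydrofuran-2-yl)methoxy]silane, via anomeric mesylate 20 (not isolated)
Conditions: MsCl, Et3N, CH2Cl2, −40 °C → reflux
Reagents that add atoms: none
Why: Lactol dehydration of the glycal-forming type: the anomeric sulfonate 20 eliminates toward C2, the only neighbouring carbon that bears hydrogen, to give the cyclic enol ether.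

Step 13
Reactants: 21 (R)-triethyl[(2-methyl-2,3-dihydrofuran-2-yl)methoxy]silane
Product: 23 1-[(5R)-5-methyl-5-{[(triethylsilyl)oxy]methyl}-4,5-dihydrofuran-2-yl]ethan-1-one, via lithiated enol ether 22 (not isolated)
Conditions: t-BuLi, THF, −78 → 0 °C; then MeC(O)N(OMe)Me, −78 °C → rt; aq. NH4Cl
Reagents that add atoms: N-methoxy-N-methylacetamide, CC(=O)N(C)OC
Why: α-Lithiation of a cyclic enol ether at the oxygen-bearing sp2 carbon followed by acylation with an N-methoxy-N-methylamide, whose chelated adduct prevents over-addition; this forms the C1–C10 bond and gives the conjugated, acid-tolerant α-alkoxy enone.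

Step 14
Reactants: 24 3,4-dibromofuran-2(5H)-one
Product: 25 3-bromo-4-vinylfuran-2(5H)-one
Conditions: tributyl(vinyl)stannane, Pd2(dba)3 (cat.), AsPh3 (cat.), THF, 50 °C
Reagents that add atoms: tributyl(vinyl)stannane, C=C[Sn](CCCC)(CCCC)CCCC
Why: Stille coupling; oxidative addition occurs selectively at the β-bromide, which is a vinylogous acyl bromide and the more electrophilic C–Br bond.

Step 15
Reactants: 25 3-bromo-4-vinylfuran-2(5H)-one
Product: 26 3-(hydroxymethyl)-4-vinylfuran-2(5H)-one
Conditions: (tributylstannyl)methanol, Pd(PPh3)4 (cat.), 1,4-dioxane, 90 °C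
Reagents that add atoms: (tributylstannyl)methanol, OC[Sn](CCCC)(CCCC)CCCC
Why: Stille hydroxymethylation of the remaining α-bromo enoate under neutral conditions introduces C13 with its oxygen.

Step 16
Reactants: 26 3-(hydroxymethyl)-4-vinylfuran-2(5H)-one
Product: 27 3-({[tert-butyl(dimethyl)silyl]oxy}methyl)-4-vinylfuran-2(5H)-one
Conditions: TBSCl, imidazole, CH2Cl2, 0 °C → rt
Reagents that add atoms: tert-butyl(chloro)dimethylsilane, CC(C)(C)[Si](C)(C)Cl
Why: Standard silylation; a silyloxy group on C13 is a poor leaving group and will not be expelled when the butenolide is later enolised.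

Step 17
Reactants: 27 3-({[tert-butyl(dimethyl)silyl]oxy}methyl)-4-vinylfuran-2(5H)-one
Product: 28 4-({[tert-butyl(dimethyl)silyl]oxy}methyl)-5-oxo-2,5-dihydrofuran-3-carbaldehyde
Conditions: O3 (1 equiv), CH2Cl2, −78 °C; then Me2S
Reagents that add atoms: ozone, [O-][O+]=O
Why: Ozone cleaves the terminal vinyl group in preference to the tetrasubstituted ring alkene, which is deactivated by the lactone carbonyl, as in the selective cleavage of the distal double bond of dienoates.

Step 18
Reactants: 23 1-[(5R)-5-methyl-5-{[(triethylsilyl)oxy]methyl}-4,5-dihydrofuran-2-yl]ethan-1-one; 28 4-({[tert-butyl(dimethyl)silyl]oxy}methyl)-5-oxo-2,5-dihydrofuran-3-carbaldehyde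
Product: 31 (3R)-3-[4-({[tert-butyl(dimethyl)silyl]oxy}methyl)-5-oxo-2,5-dihydrofuran-3-yl]-3-hydroxy-1-[(5R)-5-methyl-5-{[(triethylsilyl)oxy]methyl}-4,5-dihydrofuran-2-yl]propan-1-one, via boron enolate 29 (not isolated), via boron aldolate 30 (not isolated)
Conditions: 23, (−)-Ipc2BCl, Et3N, Et2O, 0 °C; then 28, −78 → −20 °C; then MeOH, pH 7 buffer, H2O2, 0 °C
Reagents that add atoms: none
Why: Boron-mediated aldol addition of a methyl ketone under reagent control: 23 is enolised at its methyl group to 29, and the isopinocampheyl groups direct the enolate to the Re face of aldehyde 28 in a cyclic six-membered transition state, giving the (8R) aldolate 30, which oxidative work-up releases as 31. C4 is too remote to influence the outcome, so the minor C8 epimer is a diastereomer and is removed by chromatography.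

Step 19
Reactants: 31 (3R)-aldol (name as in step 18)
Product: 33 3-({[tert-butyl(dimethyl)silyl]oxy}methyl)-4-[(1R,3S)-1,3-dihydroxy-3-[(5R)-5-methyl-5-{[(triethylsilyl)oxy]methyl}-4,5-dihydrofuran-2-yl]butyl]furan-2(5H)-one, via bromomagnesium alkoxide 32 (not isolated)
Conditions: MeMgBr (3.5 equiv), CH2Cl2/Et2O, −78 °C; aq. NH4Cl
Reagents that add atoms: methylmagnesium bromide, C[Mg]Br
Why: Chelation-controlled 1,2-addition: the first equivalent forms alkoxide 32, whose magnesium binds the C10 carbonyl in a six-membered chelate with the butenolide substituent on C8 equatorial, and axial delivery of methyl trans to that substituent gives the 8,10-syn diol, that is (10S). At −78 °C the ketone reacts faster than the lactone, whose γ-protons are at most removed reversibly.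

Step 20
Reactants: 33 (1R,3S)-diol (name as in step 19)
Product: 34 (1R,3S)-1-[4-({[tert-butyl(dimethyl)silyl]oxy}methyl)-5-oxo-2,5-dihydrofuran-3-yl]-3-hydroxy-3-[(5R)-5-methyl-5-{[(triethylsilyl)oxy]methyl}-4,5-dihydrofuran-2-yl]butyl 2-methylprop-2-enoate
Conditions: methacrylic anhydride, Et3N, 4-(dimethylamino)pyridine (cat.), CH2Cl2, 0 °C
Reagents that add atoms: methacrylic anhydride, C=C(C)C(=O)OC(=O)C(C)=C
Why: Nucleophile-catalysed acylation takes the secondary C8 hydroxyl and leaves the tertiary C10 hydroxyl free.

Step 21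
Reactants: 34 methacrylate (name as in step 20)
Product: 35 (1R,3S)-1-[4-({[tert-butyl(dimethyl)silyl]oxy}methyl)-5-oxo-2,5-dihydrofuran-3-yl]-3-hydroxy-3-[(5R)-5-(hydroxymethyl)-5-methyl-4,5-dihydrofuran-2-yl]butyl 2-methylprop-2-enoate
Conditions: HF·pyridine, pyridine, THF, 0 °C
Reagents that add atoms: none
Why: Buffered hydrogen fluoride cleaves the primary triethylsilyl ether much faster than the tert-butyldimethylsilyl ether, and the pyridine buffer protects the enol ether.

Step 22
Reactants: 35 primary alcohol (name as in step 21)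
Product: 36 (1R,3S)-1-[4-({[tert-butyl(dimethyl)silyl]oxy}methyl)-5-oxo-2,5-dihydrofuran-3-yl]-3-[(5R)-5-formyl-5-methyl-4,5-dihydrofuran-2-yl]-3-hydroxybutyl 2-methylprop-2-enoate
Conditions: Dess–Martin periodinane, NaHCO3, CH2Cl2, 0 °C → rt
Reagents that add atoms: none
Why: Buffered Dess–Martin oxidation of the only oxidisable alcohol; the tertiary hydroxyl is inert and the new aldehyde has no α-hydrogen.

Step 23
Reactants: 36 aldehyde (name as in step 22)
Product: 39 (4R,5E,8R,10S)-13-{[tert-butyl(dimethyl)silyl]oxy}-8-(methacryloyloxy)-10-[(trimethylsilyl)oxy]-1,4-epoxygermacra-1,5,7(11)-trien-12,6-olide (the silyl-protected bicyclic ylidene butenolide), via silyloxyfuran 37 (not isolated), via cyclised silyl aldol adduct 38 (not isolated)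
Conditions: TMSOTf, i-Pr2NEt, CH2Cl2 (2 mM), −78 → 0 °C; then DBU, 0 °C → rt
Reagents that add atoms: trimethylsilyl trifluoromethanesulfonate, C[Si](C)(C)OS(=O)(=O)C(F)(F)F
Why: Silylative intramolecular vinylogous Mukaiyama aldol: soft enolisation gives 2-silyloxyfuran 37 (the C10 hydroxyl is silylated in the same flask), and its C6 attacks the silyl-triflate-activated C5 aldehyde to close the nine-membered oxacycle as β-silyloxy lactone 38. DBU then removes the acidic C6–H and expels silanolate (E1cB); the ring permits only the geometry with C4 and C7 cis, that is (E), and the C13 silyl ether is too poor a leaving group to compete.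

Step 24
Reactants: 39 silyl-protected macrocycle (name as in step 23)
Product: 40 (4R,5E,8R,10S)-10,13-dihydroxy-8-(methacryloyloxy)-1,4-epoxygermacra-1,5,7(11)-trien-12,6-olide
Conditions: HF·pyridine, pyridine, THF, 0 °C → rt
Reagents that add atoms: none
Why: Buffered fluoride removes the primary allylic tert-butyldimethylsilyl ether and the tertiary trimethylsilyl ether without base, which avoids acyl migration from O8 to O13 and deprotonation at C8.

Step 25
Reactants: 40 diol (name as in step 24)
Product: 41 (4R,5E,8R,10S)-13-acetoxy-10-hydroxy-8-(methacryloyloxy)-1,4-epoxygermacra-1,5,7(11)-trien-12,6-olide (the target)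
Conditions: Ac2O, pyridine, 4-(dimethylamino)pyridine (cat.), CH2Cl2, 0 °C
Reagents that add atoms: acetic anhydride, CC(=O)OC(C)=O
Why: Acetylation of the primary allylic hydroxyl; the tertiary C10 hydroxyl does not react under these conditions.

## Compound list

1 | but-2-yn-1-ol | CC#CCO | starting material
2 | sodium 2,2-bis(2-methoxyethoxy)-3-methyl-2,5-dihydro-1,2-oxaluminol-2-uide (cyclic alkenylalanate) | CC1=CCO[Al-]1(OCCOC)OCCOC.[Na+] | intermediate
3 | (Z)-3-iodobut-2-en-1-ol | C/C(I)=C/CO | intermediate
4 | (Z)-tert-butyl[(3-iodobut-2-en-1-yl)oxy]dimethylsilane | C/C(I)=C/CO[Si](C)(C)C(C)(C)C | intermediate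
5 | (1-ethoxycyclopropoxy)trimethylsilane | CCOC1(O[Si](C)(C)C)CC1 | starting material
6 | 1-ethoxycyclopropan-1-ol | CCOC1(O)CC1 | intermediate
7 | [(E)-4-{[tert-butyl(dimethyl)silyl]oxy}but-2-en-2-yl]lithium (lithium cis to the CH2O group) | C/C([Li])=C/CO[Si](C)(C)C(C)(C)C | intermediate
8 | bromo[(Z)-4-{[tert-butyl(dimethyl)silyl]oxy}but-2-en-2-yl]magnesium | C/C([Mg]Br)=C/CO[Si](C)(C)C(C)(C)C | intermediate
9 | cyclopropanone | O=C1CC1 | intermediate
10 | 1-[(Z)-4-{[tert-butyl(dimethyl)silyl]oxy}but-2-en-2-yl]cyclopropan-1-ol | C/C(=C/CO[Si](C)(C)C(C)(C)C)C1(O)CC1 | intermediate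
11 | 1-[(Z)-4-hydroxybut-2-en-2-yl]cyclopropan-1-ol | C/C(=C/CO)C1(O)CC1 | intermediate
12 | (Z)-3-(1-hydroxycyclopropyl)but-2-en-1-yl methyl carbonate | C/C(=C/COC(=O)OC)C1(O)CC1 | intermediate
13 | (R)-2-methyl-2-vinylcyclobutan-1-one | O=C1CC[C@]1(C)C=C | intermediate
14 | (2R)-1-hydroxy-2-methyl-2-vinylcyclobutyl 3-chlorobenzenecarboperoxoate (tetrahedral peroxy adduct, C1 epimers) | OC1(OOC(=O)c2cccc(Cl)c2)CC[C@]1(C)C=C | intermediate
15 | (R)-5-methyl-5-vinyldihydrofuran-2(3H)-one | O=C1CC[C@](C)(C=C)O1 | intermediate
16 | (R)-2-methyl-5-oxotetrahydrofuran-2-carbaldehyde | O=C1CC[C@](C)(C=O)O1 | intermediate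
17 | (R)-5-(hydroxymethyl)-5-methyldihydrofuran-2(3H)-one | O=C1CC[C@](C)(CO)O1 | intermediate
18 | (R)-5-methyl-5-{[(triethylsilyl)oxy]methyl}dihydrofuran-2(3H)-one | O=C1CC[C@](C)(CO[Si](CC)(CC)CC)O1 | intermediate
19 | (5R)-5-methyl-5-{[(triethylsilyl)oxy]methyl}tetrahydrofuran-2-ol (both anomers) | OC1CC[C@](C)(CO[Si](CC)(CC)CC)O1 | intermediate
20 | (5R)-5-methyl-5-{[(triethylsilyl)oxy]methyl}tetrahydrofuran-2-yl methanesulfonate (both anomers) | CS(=O)(=O)OC1CC[C@](C)(CO[Si](CC)(CC)CC)O1 | intermediate
21 | (R)-triethyl[(2-methyl-2,3-dihydrofuran-2-yl)methoxy]silane | C1=CC[C@](C)(CO[Si](CC)(CC)CC)O1 | intermediate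
22 | [(5R)-5-methyl-5-{[(triethylsilyl)oxy]methyl}-4,5-dihydrofuran-2-yl]lithium | [Li]C1=CC[C@](C)(CO[Si](CC)(CC)CC)O1 | intermediate
23 | 1-[(5R)-5-methyl-5-{[(triethylsilyl)oxy]methyl}-4,5-dihydrofuran-2-yl]ethan-1-one | CC(=O)C1=CC[C@](C)(CO[Si](CC)(CC)CC)O1 | intermediate
24 | 3,4-dibromofuran-2(5H)-one | O=C1OCC(Br)=C1Br | starting material
25 | 3-bromo-4-vinylfuran-2(5H)-one | O=C1OCC(C=C)=C1Br | intermediate
26 | 3-(hydroxymethyl)-4-vinylfuran-2(5H)-one | O=C1OCC(C=C)=C1CO | intermediate
27 | 3-({[tert-butyl(dimethyl)silyl]oxy}methyl)-4-vinylfuran-2(5H)-one | O=C1OCC(C=C)=C1CO[Si](C)(C)C(C)(C)C | intermediate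
28 | 4-({[tert-butyl(dimethyl)silyl]oxy}methyl)-5-oxo-2,5-dihydrofuran-3-carbaldehyde | O=CC1=C(CO[Si](C)(C)C(C)(C)C)C(=O)OC1 | intermediate
29 | bis[(−)-isopinocampheyl]boron enolate of 23 | C=C(OB([C@@H]1C[C@@H]2C[C@H]([C@H]1C)C2(C)C)[C@@H]1C[C@@H]2C[C@H]([C@H]1C)C2(C)C)C1=CC[C@](C)(CO[Si](CC)(CC)CC)O1 | intermediate
30 | bis[(−)-isopinocampheyl]boron aldolate of 31 (8R) | O=C(C[C@@H](OB([C@@H]1C[C@@H]2C[C@H]([C@H]1C)C2(C)C)[C@@H]1C[C@@H]2C[C@H]([C@H]1C)C2(C)C)C1=C(CO[Si](C)(C)C(C)(C)C)C(=O)OC1)C1=CC[C@](C)(CO[Si](CC)(CC)CC)O1 | intermediate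
31 | (3R)-3-[4-({[tert-butyl(dimethyl)silyl]oxy}methyl)-5-oxo-2,5-dihydrofuran-3-yl]-3-hydroxy-1-[(5R)-5-methyl-5-{[(triethylsilyl)oxy]methyl}-4,5-dihydrofuran-2-yl]propan-1-one | O=C(C[C@@H](O)C1=C(CO[Si](C)(C)C(C)(C)C)C(=O)OC1)C1=CC[C@](C)(CO[Si](CC)(CC)CC)O1 | intermediate
32 | bromomagnesium C8 alkoxide of 31 | O=C(C[C@@H](O[Mg]Br)C1=C(CO[Si](C)(C)C(C)(C)C)C(=O)OC1)C1=CC[C@](C)(CO[Si](CC)(CC)CC)O1 | intermediate
33 | 3-({[tert-butyl(dimethyl)silyl]oxy}methyl)-4-[(1R,3S)-1,3-dihydroxy-3-[(5R)-5-methyl-5-{[(triethylsilyl)oxy]methyl}-4,5-dihydrofuran-2-yl]butyl]furan-2(5H)-one | C[C@](O)(C[C@@H](O)C1=C(CO[Si](C)(C)C(C)(C)C)C(=O)OC1)C1=CC[C@](C)(CO[Si](CC)(CC)CC)O1 | intermediate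
34 | (1R,3S)-1-[4-({[tert-butyl(dimethyl)silyl]oxy}methyl)-5-oxo-2,5-dihydrofuran-3-yl]-3-hydroxy-3-[(5R)-5-methyl-5-{[(triethylsilyl)oxy]methyl}-4,5-dihydrofuran-2-yl]butyl 2-methylprop-2-enoate | C=C(C)C(=O)O[C@H](C[C@](C)(O)C1=CC[C@](C)(CO[Si](CC)(CC)CC)O1)C1=C(CO[Si](C)(C)C(C)(C)C)C(=O)OC1 | intermediate
35 | (1R,3S)-1-[4-({[tert-butyl(dimethyl)silyl]oxy}methyl)-5-oxo-2,5-dihydrofuran-3-yl]-3-hydroxy-3-[(5R)-5-(hydroxymethyl)-5-methyl-4,5-dihydrofuran-2-yl]butyl 2-methylprop-2-enoate | C=C(C)C(=O)O[C@H](C[C@](C)(O)C1=CC[C@](C)(CO)O1)C1=C(CO[Si](C)(C)C(C)(C)C)C(=O)OC1 | intermediate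
36 | (1R,3S)-1-[4-({[tert-butyl(dimethyl)silyl]oxy}methyl)-5-oxo-2,5-dihydrofuran-3-yl]-3-[(5R)-5-formyl-5-methyl-4,5-dihydrofuran-2-yl]-3-hydroxybutyl 2-methylprop-2-enoate | C=C(C)C(=O)O[C@H](C[C@](C)(O)C1=CC[C@](C)(C=O)O1)C1=C(CO[Si](C)(C)C(C)(C)C)C(=O)OC1 | intermediate
37 | (1R,3S)-1-[4-({[tert-butyl(dimethyl)silyl]oxy}methyl)-5-[(trimethylsilyl)oxy]furan-3-yl]-3-[(5R)-5-formyl-5-methyl-4,5-dihydrofuran-2-yl]-3-[(trimethylsilyl)oxy]butyl 2-methylprop-2-enoate | C=C(C)C(=O)O[C@H](C[C@](C)(O[Si](C)(C)C)C1=CC[C@](C)(C=O)O1)c1coc(O[Si](C)(C)C)c1CO[Si](C)(C)C(C)(C)C | intermediate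
38 | (4R,8R,10S)-13-{[tert-butyl(dimethyl)silyl]oxy}-8-(methacryloyloxy)-5,10-bis[(trimethylsilyl)oxy]-1,4-epoxygermacra-1,7(11)-dien-12,6-olide (C5 and C6 epimers) | C=C(C)C(=O)O[C@@H]1C[C@](C)(O[Si](C)(C)C)C2=CC[C@](C)(C(O[Si](C)(C)C)C3OC(=O)C(CO[Si](C)(C)C(C)(C)C)=C31)O2 | intermediate
39 | (4R,5E,8R,10S)-13-{[tert-butyl(dimethyl)silyl]oxy}-8-(methacryloyloxy)-10-[(trimethylsilyl)oxy]-1,4-epoxygermacra-1,5,7(11)-trien-12,6-olide | C=C(C)C(=O)O[C@@H]1C[C@](C)(O[Si](C)(C)C)C2=CC[C@](C)(/C=C3/OC(=O)C(CO[Si](C)(C)C(C)(C)C)=C31)O2 | intermediate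
40 | (4R,5E,8R,10S)-10,13-dihydroxy-8-(methacryloyloxy)-1,4-epoxygermacra-1,5,7(11)-trien-12,6-olide | C=C(C)C(=O)O[C@@H]1C[C@](C)(O)C2=CC[C@](C)(/C=C3/OC(=O)C(CO)=C31)O2 | intermediate
41 | (4R,5E,8R,10S)-13-acetoxy-10-hydroxy-8-(methacryloyloxy)-1,4-epoxygermacra-1,5,7(11)-trien-12,6-olide | C=C(C)C(=O)O[C@@H]1C[C@](C)(O)C2=CC[C@](C)(/C=C3/OC(=O)C(COC(C)=O)=C31)O2 | target

## Step count and least certain steps

Total: 25 steps. Longest linear sequence: 20 steps (steps 1, 2, 4–13 and 18–25); step 3 and steps 14–17 are side branches.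

**Step 8 (key step).** The most likely fault is partial epoxidation of the vinyl group running alongside the ring enlargement. Acid-promoted ionisation of the tertiary allylic C–O bond of the product would lower the enantiomeric purity, and the volatile ketone can be lost on handling. Fallback, from 13 back to 17: 13 is treated with an excess of the peracid (NaHCO3, CH2Cl2, rt), so that ring enlargement and epoxidation both go to completion and give (5R)-5-methyl-5-(oxiran-2-yl)dihydrofuran-2(3H)-one F1. Periodic acid (H5IO6, THF/H2O) cleaves the terminal epoxide to aldehyde 16, which NaBH4 reduces to 17. The epoxidation thus becomes productive and the ozonolysis is not needed.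

**Step 23 (ring closure).** The likely fault is failure of the nine-membered ring to close at a useful rate, so that intermolecular aldol oligomerisation or Lewis-acid damage to the enol ether takes over. Prolonged exposure to DBU can also deprotonate C8 once C6 has no hydrogen left. Fallback, from 36 back to 39, replacing the reversible aldol by an olefination: 36 is converted at −78 °C into silyloxyfuran 37 (TMSOTf, Et3N) and brominated at C6 with N-bromosuccinimide to give (1R,3S)-1-[2-bromo-4-({[tert-butyl(dimethyl)silyl]oxy}methyl)-5-oxo-2,5-dihydrofuran-3-yl]-3-[(5R)-5-formyl-5-methyl-4,5-dihydrofuran-2-yl]-3-[(trimethylsilyl)oxy]butyl 2-methylprop-2-enoate F2. Arbuzov reaction with trimethyl phosphite gives the corresponding C6 dimethyl phosphonate F3. An intramolecular Horner–Wadsworth–Emmons reaction (LiCl, DBU, MeCN, high dilution) then forms C5=C6 irreversibly and gives 39.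

**Step 19 (methyl addition).** The likely fault is weak facial discrimination, because 1,3-chelation in an open chain competes with coordination of magnesium to the ring oxygen; attack or deprotonation at the butenolide is a second concern. Fallback, from 31 back to 33, replacing substrate control by reagent control: 31 is silylated (TMSCl, imidazole) to (3R)-3-[4-({[tert-butyl(dimethyl)silyl]oxy}methyl)-5-oxo-2,5-dihydrofuran-3-yl]-1-[(5R)-5-methyl-5-{[(triethylsilyl)oxy]methyl}-4,5-dihydrofuran-2-yl]-3-[(trimethylsilyl)oxy]propan-1-one F4. Catalytic asymmetric methylation of the enone carbonyl (Me2Zn, Ti(OiPr)4, the enantiomer of trans-1,2-bis(hydroxycamphorsulfonylamino)cyclohexane that gives 10S, toluene, rt) gives 3-({[tert-butyl(dimethyl)silyl]oxy}methyl)-4-[(1R,3S)-3-hydroxy-3-[(5R)-5-methyl-5-{[(triethylsilyl)oxy]methyl}-4,5-dihydrofuran-2-yl]-1-[(trimethylsilyl)oxy]butyl]furan-2(5H)-one F5; this reagent does not attack lactones. Brief treatment with buffered HF·pyridine at −20 °C removes the trimethylsilyl group and gives 33.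

**Step 18 (aldol).** The likely fault is only moderate face selectivity of the isopinocampheylboron enolate of a methyl ketone, together with amine-induced enolisation of aldehyde 28 before it is consumed. Fallback, from 23 (with 28) back to 31, replacing the closed boron transition state by a catalysed open one: 23 is converted (TMSOTf, Et3N, 0 °C) into triethyl{[(2R)-2-methyl-5-{1-[(trimethylsilyl)oxy]ethenyl}-2,3-dihydrofuran-2-yl]methoxy}silane F6. A Mukaiyama aldol addition to 28, catalysed by the (acyloxy)borane made from (2R,3R)-2-O-(2,6-diisopropoxybenzoyl)tartaric acid (or its enantiomer, chosen for Re-face attack) and BH3·THF in EtCN at −78 °C, gives the β-silyloxy ketone F7, which is the same compound as F4. Brief buffered HF·pyridine then gives 31.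

## Further compounds

F1 | step 8 | (5R)-5-methyl-5-(oxiran-2-yl)dihydrofuran-2(3H)-one (both oxirane epimers) | O=C1CC[C@](C)(C2CO2)O1
F2 | step 23 | (1R,3S)-1-[2-bromo-4-({[tert-butyl(dimethyl)silyl]oxy}methyl)-5-oxo-2,5-dihydrofuran-3-yl]-3-[(5R)-5-formyl-5-methyl-4,5-dihydrofuran-2-yl]-3-[(trimethylsilyl)oxy]butyl 2-methylprop-2-enoate | C=C(C)C(=O)O[C@H](C[C@](C)(O[Si](C)(C)C)C1=CC[C@](C)(C=O)O1)C1=C(CO[Si](C)(C)C(C)(C)C)C(=O)OC1Br
F3 | step 23 | (1R,3S)-1-[4-({[tert-butyl(dimethyl)silyl]oxy}methyl)-2-(dimethoxyphosphoryl)-5-oxo-2,5-dihydrofuran-3-yl]-3-[(5R)-5-formyl-5-methyl-4,5-dihydrofuran-2-yl]-3-[(trimethylsilyl)oxy]butyl 2-methylprop-2-enoate | C=C(C)C(=O)O[C@H](C[C@](C)(O[Si](C)(C)C)C1=CC[C@](C)(C=O)O1)C1=C(CO[Si](C)(C)C(C)(C)C)C(=O)OC1P(=O)(OC)OC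
F4 | step 19 | (3R)-3-[4-({[tert-butyl(dimethyl)silyl]oxy}methyl)-5-oxo-2,5-dihydrofuran-3-yl]-1-[(5R)-5-methyl-5-{[(triethylsilyl)oxy]methyl}-4,5-dihydrofuran-2-yl]-3-[(trimethylsilyl)oxy]propan-1-one | O=C(C[C@@H](O[Si](C)(C)C)C1=C(CO[Si](C)(C)C(C)(C)C)C(=O)OC1)C1=CC[C@](C)(CO[Si](CC)(CC)CC)O1
F5 | step 19 | 3-({[tert-butyl(dimethyl)silyl]oxy}methyl)-4-[(1R,3S)-3-hydroxy-3-[(5R)-5-methyl-5-{[(triethylsilyl)oxy]methyl}-4,5-dihydrofuran-2-yl]-1-[(trimethylsilyl)oxy]butyl]furan-2(5H)-one | C[C@](O)(C[C@@H](O[Si](C)(C)C)C1=C(CO[Si](C)(C)C(C)(C)C)C(=O)OC1)C1=CC[C@](C)(CO[Si](CC)(CC)CC)O1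
F6 | step 18 | triethyl{[(2R)-2-methyl-5-{1-[(trimethylsilyl)oxy]ethenyl}-2,3-dihydrofuran-2-yl]methoxy}silane | C=C(O[Si](C)(C)C)C1=CC[C@](C)(CO[Si](CC)(CC)CC)O1
F7 | step 18 | (3R)-3-[4-({[tert-butyl(dimethyl)silyl]oxy}methyl)-5-oxo-2,5-dihydrofuran-3-yl]-1-[(5R)-5-methyl-5-{[(triethylsilyl)oxy]methyl}-4,5-dihydrofuran-2-yl]-3-[(trimethylsilyl)oxy]propan-1-one (same compound as F4) | O=C(C[C@@H](O[Si](C)(C)C)C1=C(CO[Si](C)(C)C(C)(C)C)C(=O)OC1)C1=CC[C@](C)(CO[Si](CC)(CC)CC)O1
A1 | alternative 1 | (1R,7R)-1-[4-({[tert-butyl(dimethyl)silyl]oxy}methyl)-5-[(triisopropylsilyl)oxy]furan-3-yl]-7-hydroxy-1-[(4-methoxybenzyl)oxy]-7-methyl-8-[(triethylsilyl)oxy]oct-4-yn-3-one | O=C(C[C@@H](OCc1ccc(OC)cc1)c1coc(O[Si](C(C)C)(C(C)C)C(C)C)c1CO[Si](C)(C)C(C)(C)C)C#CC[C@@](C)(O)CO[Si](CC)(CC)CC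
A2 | alternative 1 | (R)-triethyl[(2-methyloxiran-2-yl)methoxy]silane | C[C@]1(CO[Si](CC)(CC)CC)CO1
A3 | alternative 1 | (3R)-3-[4-({[tert-butyl(dimethyl)silyl]oxy}methyl)-5-[(triisopropylsilyl)oxy]furan-3-yl]-N-methoxy-3-[(4-methoxybenzyl)oxy]-N-methylpropanamide | CON(C)C(=O)C[C@@H](OCc1ccc(OC)cc1)c1coc(O[Si](C(C)C)(C(C)C)C(C)C)c1CO[Si](C)(C)C(C)(C)C
A4 | alternative 1 | acetylene | C#C
A5 | alternative 2 | (1S,4R,5E,8R,10S)-13-acetoxy-1,10-dihydroxy-8-(methacryloyloxy)-1,4-epoxygermacra-5,7(11)-dien-12,6-olide (C1 hemiketal) | C=C(C)C(=O)O[C@@H]1C[C@](C)(O)[C@]2(O)CC[C@](C)(/C=C3/OC(=O)C(COC(C)=O)=C31)O2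
A6 | alternative 2 | (4R,8R,10S)-13-acetoxy-4,5-epoxy-10-hydroxy-8-(methacryloyloxy)-1-oxogermacr-7(11)-en-12,6-olide (C5 and C6 as set by its own synthesis) | C=C(C)C(=O)O[C@@H]1C[C@](C)(O)C(=O)CC[C@@]2(C)OC2C2OC(=O)C(COC(C)=O)=C21
A7 | alternative 3 | (5R)-2-[(2S,4R)-4-[4-({[tert-butyl(dimethyl)silyl]oxy}methyl)furan-3-yl]-4-[(4-methoxybenzyl)oxy]-2-[(triethylsilyl)oxy]butan-2-yl]-5-{[(tert-butyldiphenylsilyl)oxy]methyl}-5-methyl-4,5-dihydrofuran | C1(=CC[C@](C)(CO[Si](c2ccccc2)(c2ccccc2)C(C)(C)C)O1)[C@@](C)(O[Si](CC)(CC)CC)C[C@@H](OCc1ccc(OC)cc1)c1cocc1CO[Si](C)(C)C(C)(C)C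
A8 | alternative 3 | (R)-1-[(tert-butyldiphenylsilyl)oxy]-2-methylpent-4-en-2-yl (2S,4R)-4-[4-({[tert-butyl(dimethyl)silyl]oxy}methyl)furan-3-yl]-4-[(4-methoxybenzyl)oxy]-2-methyl-2-[(triethylsilyl)oxy]butanoate | C=CC[C@](C)(CO[Si](c1ccccc1)(c1ccccc1)C(C)(C)C)OC(=O)[C@@](C)(O[Si](CC)(CC)CC)C[C@@H](OCc1ccc(OC)cc1)c1cocc1CO[Si](C)(C)C(C)(C)C
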